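Start from what cannot change: free catalyst, catalyst intermediates A and B, trapped intermediate and spent catalyst add up to the catalyst charged, at any moment in these flasks.

| flask | starting material | reagent | capture agent | free catalyst | temperature | time |
|---|---|---|---|---|---|---|
| south-west | 5.0 mM | 1.00 equiv | 1.50 mM | 6.6 mol% | −5 °C | 12 s |
| south-east | 5.0 mM | 1.00 equiv | 1.50 mM | 6.6 mol% | 55 °C | 12 s |
| north-west | 5.0 mM | 1.00 equiv | 1.50 mM | 6.6 mol% | 25 °C | 12 s |

    reagent + free catalyst → catalyst intermediate A (k1 = 2310 M⁻¹ s⁻¹, Ea1 = 36.0 kJ mol⁻¹)
    catalyst intermediate B → free catalyst + target (k2 = 0.475 s⁻¹, Ea2 = 76.0 kJ mol⁻¹)
    starting material + catalyst intermediate A → catalyst intermediate B (k3 = 387 M⁻¹ s⁻¹, Ea3 = 43.0 kJ mol⁻¹)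
    catalyst intermediate A + target → spent catalyst (k4 = 15.8 M⁻¹ s⁻¹, Ea4 = 54.0 kJ mol⁻¹)
    catalyst intermediate B + capture agent → trapped intermediate (k5 = 166 M⁻¹ s⁻¹, Ea5 = 44.0 kJ mol⁻¹)
    (constants at 25 °C)

- the constants hold at 25 °C; other temperatures follow from the activation energies

1. the flask with the highest amount of target, in percent of the starting material charged ("all alike" if they lie within 1.5 percentage points) (south-west / south-east / north-west / all alike)
2. final target, as a percentage of the starting material charged, in south-west
3. final target, as a percentage of the starting material charged, in south-east
4. final target, as a percentage of the starting material charged, in north-west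

- Follow one catalyst: each visit to catalyst intermediate B ends in target or in trapped intermediate. So take N, the rate constant of target release over the rate constant of capture times the capture agent concentration, which is 1.91 in north-west: the target made per catalyst lost to capture, a selectivity factor.
- As a first estimate, hold the capture agent at its charge, because the catalyst charge of 0.330 mM is less than the 1.50 mM of capture agent; capture can still use up to 22.0 % of that charge, and N rises as it does.
- Read the end state off N: the estimated target once the catalyst is lost, in percent of starting material, is the catalyst loading times N.
- Heat raises N because target release has the larger activation energy, 76.0 kJ mol⁻¹ against 44.0 kJ mol⁻¹. N is 0.450 in south-west and 6.21 in south-east.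
- These end estimates are therefore 2.97 % in south-west, 12.6 % in north-west and 41.0 % in south-east, so expect south-east highest.
- Test whether N is enough, since the end estimate applies once the catalyst is lost. Let x be the capture rate constant times capture agent concentration times run time, counted as if the whole catalyst charge sat as catalyst intermediate B; the share lost is then one minus exp(−x).
- In south-east x is 15.1 and in north-west 2.99, both above one, so commit to 41.0 % and 12.0 %.
- In south-west x is 0.410, below one, so 33.6 % of the catalyst is lost and target comes to 0.999 %.
- The forecast named south-east, with 0.8 % in south-west, 39 % in south-east and 11.8 % in north-west, on the ground that “trapping of B kills the catalyst”.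
- The simulation gives south-east highest, with 0.674 % in south-west, 39.3 % in south-east and 11.6 % in north-west. In south-west at 12.0 s, trapped intermediate holds 22.1 % of the catalyst charged, against the 33.6 % reckoned. Loading times N times that reading gives 0.657 % of target.
- Use N on the north-west flask with 0.38 mM of capture agent: N becomes 7.53, and its trapped intermediate of 2.35 % of the starting material gives 17.7 % of target. The simulation gives 21.0 %.

All constants were set for the occasion; the result is computed.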